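Two questions stand on the cedar flask: the reacted part comes from the loss of Z, and one ratio turns that part into the E that the average needs.

all flasks: X 1.3 mM
- cedar: Z 0.26 M; the very flask that is asked about, followed so far
- oak: Z 0.39 M; run made earlier
- flask: Z 0.26 M; time 5.0 min

cedar run (percent of the Z charged)

| time / s | E / % | Z / % |
|---|---|---|
| 10.0 | 0.5 | 97.6 |
| 12.0 | 0.3 | 96.4 |
| 25.0 | 0 | 96.6 |
| 60.0 | 0 | 92.6 |

oak run (percent of the Z charged)

| time / min | E / % | Z / % |
|---|---|---|
| 0.417 | 0.3 | 98.4 |
| 1.33 | 2.6 | 88.4 |
| 2.50 | 4.5 | 80.4 |
| 4.00 | 9.6 | 67.5 |

(scatter of a reading: 1 percentage point)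

* average number of monomer units in a chain (chains begun, living or dead) at 5.0 min
* part of the Z that has reacted at 5.0 min

- the average divides the monomer in chains by the number of chains begun, living and dead together
- what was read earlier has a scatter of 1 percentage point, one standard deviation
- the earlier runs do not show the number of chains; that part of a forecast is a guess

E gained divided by Z lost compares the two at one moment of a run. The last oak reading gives 0.295 as the share of lost Z found as E, the selectivity in the usual term. But the share may drift as a run goes on: oak at 1.33 min reads 0.224, though with the scatter of the readings. So it is best carried to a flask at a similar reacted part, and oak's last reading stands at 32.5%.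

Oak's loss, taken as first order in Z, gives 0.00164 s⁻¹, so cedar would reach 38.8% at 5.0 min. Yet oak holds more Z. Cedar's own reading at 60.0 s leads to 31.9%, but that rests on a loss of 7.40% against a scatter of 1 percentage point. The midpoint, 35.4%, lies close to oak's reacted part, so the share may be used, and c(E) comes to 27.2 mM.

If every X has begun one chain, the average is 20.9. The objection is that the readings do not count chains, and X still unreacted has begun none. So this figure is likely a low estimate.

The forecast gives 35% (range 29% to 41%) and an average of 28 (range 14 to 70), above this figure, and grants that “The chain count is a guess”.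

The cedar flask gives 36.0% reacted and an average of 39.6.

    Z + D → E + D, rate k1*[D]*[Z] (k = 1.00 M⁻¹ s⁻¹)
    Z → J (k = 9.90 × 10⁻⁴ s⁻¹)
    Z + X → G (k = 0.00370 M⁻¹ s⁻¹)
    Z + X → D + E (k = 0.0160 M⁻¹ s⁻¹)

Of the X charge, 28% is left at 5.00 min, and that X has begun no chain. Oak's share times the reacted part gives 10.6% E, and the flask holds 11.5%, a share of 0.320. The same flask left until 20 min keeps 11.4% of its Z, and its share reads 0.413.

The readings were generated by integration with constants of no real substance, noise included.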